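**Strategy.** The side chain is cut between C11 and C12, inside the third prenyl unit counted from the ring. C11 is an olefinic carbon carrying a methyl group and, trans to the chain, the CH2 of the tail; this geminal pattern is read as a 1,1-dichloroalkene. In one pot a C36 terminal 1,3-diene is hydroborated, the homoallyl-9-BBN is coupled trans-selectively with the dichloroalkene terminus of the ring-bearing fragment (quinone masked as tetramethoxyarene), and the remaining C–Cl bond is methylated with retention. Three building blocks thus give the (E)-trisubstituted alkene and the whole side chain; oxidative demethylation then releases the quinone.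

Key step: step 13

Assumptions: side-chain carbons are numbered C1 (ring CH2) to C40. The single stereocentre, C35, is S in the target; it is carried in unchanged from (R)-citronellyl bromide, and the descriptor changes only because the CIP priorities of the two chain arms swap. Compounds 1, 3, 11 and 16 are taken as commercially available.

**Ring-bearing fragment (steps 1–5)**

Step 1
Reactants: 1 2,3,4,5-tetramethoxytoluene
Product: 2 1-bromo-2,3,4,5-tetramethoxy-6-methylbenzene
Conditions: NBS, MeCN, 0 °C to rt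
Reagents that add atoms: N-bromosuccinimide, O=C1CCC(=O)N1Br
Why: Electrophilic aromatic bromination of a strongly activated ring that has a single free position, so only one regioisomer can form.

Step 2
Reactants: 2 1-bromo-2,3,4,5-tetramethoxy-6-methylbenzene; 3 (2E,6E)-farnesyl bromide
Product: 6 1-[(2E,6E)-3,7,11-trimethyldodeca-2,6,10-trien-1-yl]-2,3,4,5-tetramethoxy-6-methylbenzene, via aryllithium 4 (not isolated), via arylcopper 5 (not isolated)
Conditions: n-BuLi, THF, −78 °C; CuBr·SMe2, −78 to −40 °C; then 3, −78 °C to 0 °C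
Reagents that add atoms: n-butyllithium, [Li]CCCC (lithium stays only in 4); CuBr·SMe2, CSC.[Cu]Br (copper stays only in 5)
Why: Bromine–lithium exchange, transmetalation to monovalent copper and SN2 allylation of the arylcopper at the primary carbon of the allylic bromide should keep the 2E geometry and avoid the SN2′ product.

Step 3
Reactants: 6 1-[(2E,6E)-3,7,11-trimethyldodeca-2,6,10-trien-1-yl]-2,3,4,5-tetramethoxy-6-methylbenzene
Product: 8 2,2-dimethyl-3-[(3E,7E)-3,7-dimethyl-9-(2,3,4,5-tetramethoxy-6-methylphenyl)nona-3,7-dien-1-yl]oxirane (racemic), via bromohydrin 7 (not isolated)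
Conditions: NBS, THF/H2O, 0 °C; then K2CO3, MeOH, rt
Reagents that add atoms: water, O; N-bromosuccinimide, O=C1CCC(=O)N1Br (bromine stays only in 7)
Why: Terminal-selective bromohydrin formation in aqueous THF (bromonium ion at the least hindered, terminal trisubstituted alkene, water attack at the tertiary carbon) followed by base-mediated ring closure gives the terminal epoxide, whose configuration is irrelevant because that carbon becomes the aldehyde carbon in step 4.

Step 4
Reactants: 8 terminal epoxide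
Product: 9 (4E,8E)-4,8-dimethyl-10-(2,3,4,5-tetramethoxy-6-methylphenyl)deca-4,8-dienal
Conditions: H5IO6, THF/Et2O, 0 °C
Reagents that add atoms: none
Why: Periodic acid opens the epoxide to the vicinal diol and cleaves it (Malaprade glycol cleavage), removing three carbons as acetone and leaving the former epoxide oxygen on the aldehyde without touching the trisubstituted alkenes.

Step 5
Reactants: 9 (4E,8E)-4,8-dimethyl-10-(2,3,4,5-tetramethoxy-6-methylphenyl)deca-4,8-dienal
Product: 10 1-[(2E,6E)-11,11-dichloro-3,7-dimethylundeca-2,6,10-trien-1-yl]-2,3,4,5-tetramethoxy-6-methylbenzene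
Conditions: PPh3, CCl4, MeCN, rt
Reagents that add atoms: carbon tetrachloride, ClC(Cl)(Cl)Cl
Why: Wittig-type dichloromethylenation by Ph3P=CCl2, generated in the flask from PPh3 and CCl4, converts the aldehyde into the 1,1-dichloroalkene.

**Tail fragment (steps 6–12)**

Step 6
Reactants: 11 (2E,6E,10E)-geranylgeraniol
Product: 12 (2E,6E,10E)-1-bromo-3,7,11,15-tetramethylhexadeca-2,6,10,14-tetraene
Conditions: PBr3, Et2O, −10 °C
Reagents that add atoms: phosphorus tribromide, BrP(Br)Br
Why: Low-temperature substitution of the primary allylic alcohol via its phosphite ester should give the bromide without allylic transposition or loss of the 2E geometry.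

Step 7
Reactants: 12 (2E,6E,10E)-1-bromo-3,7,11,15-tetramethylhexadeca-2,6,10,14-tetraene
Product: 13 trimethyl[(5E,9E,13E)-6,10,14,18-tetramethylnonadeca-5,9,13,17-tetraen-1-yn-1-yl]silane
Conditions: 1-(trimethylsilyl)propyne, n-BuLi, THF, −78 °C; then 12, −78 °C to 0 °C
Reagents that add atoms: 1-(trimethylsilyl)propyne, CC#C[Si](C)(C)C
Why: SN2 alkylation of the propargylic lithium reagent at the primary allylic carbon, with the silyl group suppressing allenyl products, adds the three carbons that become C14 to C16.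

Step 8
Reactants: 13 trimethyl[(5E,9E,13E)-6,10,14,18-tetramethylnonadeca-5,9,13,17-tetraen-1-yn-1-yl]silane
Product: 14 (2E,6E,10E,14E)-2,6,10,14-tetramethyl-19-(trimethylsilyl)nonadeca-2,6,10,14-tetraen-18-yn-1-ol
Conditions: SeO2 (cat.), t-BuOOH, salicylic acid (cat.), CH2Cl2, 0 °C to rt, stopped at partial conversion
Reagents that add atoms: tert-butyl hydroperoxide, CC(C)(C)OO (terminal oxidant); SeO2, O=[Se]=O (oxygen carrier)
Why: SeO2-catalysed allylic hydroxylation (ene reaction, then [2,3]-sigmatropic shift) should oxidise the (E)-methyl group of the terminal isopropylidene unit, which fixes the 2E geometry of the new allylic alcohol.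

Step 9
Reactants: 14 (2E,6E,10E,14E)-2,6,10,14-tetramethyl-19-(trimethylsilyl)nonadeca-2,6,10,14-tetraen-18-yn-1-ol
Product: 15 [(5E,9E,13E,17E)-19-bromo-6,10,14,18-tetramethylnonadeca-5,9,13,17-tetraen-1-yn-1-yl]trimethylsilane
Conditions: CBr4, PPh3, CH2Cl2, 0 °C
Reagents that add atoms: carbon tetrabromide, BrC(Br)(Br)Br
Why: The Appel reaction converts the primary allylic alcohol to the bromide under neutral conditions without allylic transposition.

Step 10
Reactants: 15 allylic bromide; 16 (R)-citronellyl bromide [(6R)-8-bromo-2,6-dimethyloct-2-ene]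
Product: 18 trimethyl[(5E,9E,13E,17E,22S)-6,10,14,18,22,26-hexamethylheptacosa-5,9,13,17,25-pentaen-1-yn-1-yl]silane, via Grignard reagent 17 (not isolated)
Conditions: 16, Mg, THF, rt; then 15, Li2CuCl4 (cat.), THF, −78 °C to 0 °C
Reagents that add atoms: magnesium, [Mg] (stays only in 17)
Why: Copper-catalysed sp3–sp3 coupling of a primary alkyl Grignard reagent with a primary allylic bromide should occur at the α-carbon with retention of the E geometry, and the stereocentre of the target is brought in unchanged from the chiral pool in 16.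

Step 11
Reactants: 18 silylalkyne
Product: 19 (5E,9E,13E,17E,22S)-6,10,14,18,22,26-hexamethylheptacosa-5,9,13,17,25-pentaen-1-yne
Conditions: K2CO3 (cat.), MeOH/THF, rt
Reagents that add atoms: none
Why: Base-catalysed methanolysis of the alkynyl C–Si bond (protodesilylation) frees the terminal alkyne.

Step 12
Reactants: 19 terminal alkyne
Product: 21 (3E,7E,11E,15E,19E,24S)-4,8,12,16,20,24,28-heptamethylnonacosa-1,3,7,11,15,19,27-heptaene, via alkenylalane 20 (not isolated)
Conditions: Me3Al, Cp2ZrCl2 (cat.), CH2Cl2, 0 °C to rt; then vinyl bromide, ZnCl2 (cat.), Pd(PPh3)4 (cat.), THF, rt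
Reagents that add atoms: trimethylaluminium, C[Al](C)C; vinyl bromide, C=CBr
Why: Zirconium-catalysed syn-carboalumination (Negishi carboalumination) places methyl on the internal and aluminium on the terminal alkyne carbon, and palladium-catalysed cross-coupling of the alkenylalane with vinyl bromide with retention then gives the (3E)-diene.

**Fragment union and end game (steps 13–14)**

Step 13
Reactants: 21 C36 terminal diene; 10 ring-bearing 1,1-dichloroalkene
Product: 24 1-[(2E,6E,10E,14E,18E,22E,26E,30E,35S)-3,7,11,15,19,23,27,31,35,39-decamethyltetraconta-2,6,10,14,18,22,26,30,38-nonaen-1-yl]-2,3,4,5-tetramethoxy-6-methylbenzene, via alkylborane 22 (not isolated), via chloroalkene 23 (not isolated)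
Conditions: 21, 9-BBN, THF, 0 °C to rt; then 10, Pd2(dba)3 (cat.), Xantphos, anhydrous K3PO4, THF, 65 °C; then Me2Zn, Pd(tBu3P)2 (cat.), 50 °C, one pot
Reagents that add atoms: dimethylzinc, C[Zn]C; 9-borabicyclo[3.3.1]nonane, B1C2CCCC1CCC2 (boron stays only in 22)
Why: Anti-Markovnikov hydroboration of the monosubstituted terminus of 21 gives homoallylborane 22; zerovalent palladium then inserts into the C–Cl bond of 10 that is trans to the chain (cis to H, the less hindered one), and transmetalation of the phosphate-activated B-alkyl group followed by reductive elimination forms the C11–C12 bond to give (Z)-chloroalkene 23. A second oxidative addition into the remaining, more hindered C–Cl bond by the electron-rich Pd(tBu3P)2 catalyst, transmetalation from Me2Zn and reductive elimination should install the C11 methyl group with retention, so that the tail ends up trans to the chain (10E). The closest known reaction types are the trans-selective B-alkyl Suzuki–Miyaura monoalkylation of 1,1-dichloro-1-alkenes and the Negishi methylation of (Z)-2-chloro-2-alkenes, here run in sequence in one flask. No ring is closed and no stereocentre is formed; the only new stereoelement, the C10=C11 geometry, is controlled by the order of the two oxidative additions, which the substrate dictates through the cis or trans relation of each chlorine to the C9 methylene. The step needs site selectivity of 9-BBN for the vinyl group over the six trisubstituted alkenes of 21 (secured by the steric demand of 9-BBN), mono- over dialkylation (secured by the low reactivity of 23 toward the Xantphos catalyst and a near-stoichiometric amount of 22), and retention in the methylation (secured by the bulky monophosphine, which suppresses isomerisation of the alkenylpalladium intermediate).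

Step 14
Reactants: 24 tetramethoxyarene with the complete side chain
Product: 25 2-[(2E,6E,10E,14E,18E,22E,26E,30E,35S)-3,7,11,15,19,23,27,31,35,39-decamethyltetraconta-2,6,10,14,18,22,26,30,38-nonaen-1-yl]-5,6-dimethoxy-3-methylcyclohexa-2,5-diene-1,4-dione
Conditions: (NH4)2Ce(NO3)6, MeCN/H2O, 0 °C
Reagents that add atoms: water, O
Why: Oxidative demethylation by tetravalent cerium of the para-related methoxy groups flanking the two alkyl substituents (two one-electron oxidations, water attack, loss of methanol) should give the para-quinone and leave the isolated alkenes and the remote stereocentre untouched.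

**Compound list**

1 | 2,3,4,5-tetramethoxytoluene | Cc1cc(OC)c(OC)c(OC)c1OC | starting material
2 | 1-bromo-2,3,4,5-tetramethoxy-6-methylbenzene | Cc1c(Br)c(OC)c(OC)c(OC)c1OC | intermediate
3 | (2E,6E)-farnesyl bromide | BrC/C=C(\C)CC/C=C(\C)CCC=C(C)C | starting material
4 | (2,3,4,5-tetramethoxy-6-methylphenyl)lithium | [Li]c1c(C)c(OC)c(OC)c(OC)c1OC | intermediate
5 | (2,3,4,5-tetramethoxy-6-methylphenyl)copper | [Cu]c1c(C)c(OC)c(OC)c(OC)c1OC | intermediate
6 | 1-[(2E,6E)-3,7,11-trimethyldodeca-2,6,10-trien-1-yl]-2,3,4,5-tetramethoxy-6-methylbenzene | COc1c(OC)c(OC)c(OC)c(C)c1C/C=C(\C)CC/C=C(\C)CCC=C(C)C | intermediate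
7 | (6E,10E)-3-bromo-2,6,10-trimethyl-12-(2,3,4,5-tetramethoxy-6-methylphenyl)dodeca-6,10-dien-2-ol (racemic) | COc1c(OC)c(OC)c(OC)c(C)c1C/C=C(\C)CC/C=C(\C)CCC(Br)C(C)(C)O | intermediate
8 | 2,2-dimethyl-3-[(3E,7E)-3,7-dimethyl-9-(2,3,4,5-tetramethoxy-6-methylphenyl)nona-3,7-dien-1-yl]oxirane (racemic) | COc1c(OC)c(OC)c(OC)c(C)c1C/C=C(\C)CC/C=C(\C)CCC1OC1(C)C | intermediate
9 | (4E,8E)-4,8-dimethyl-10-(2,3,4,5-tetramethoxy-6-methylphenyl)deca-4,8-dienal | COc1c(OC)c(OC)c(OC)c(C)c1C/C=C(\C)CC/C=C(\C)CCC=O | intermediate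
10 | 1-[(2E,6E)-11,11-dichloro-3,7-dimethylundeca-2,6,10-trien-1-yl]-2,3,4,5-tetramethoxy-6-methylbenzene | COc1c(OC)c(OC)c(OC)c(C)c1C/C=C(\C)CC/C=C(\C)CCC=C(Cl)Cl | intermediate
11 | (2E,6E,10E)-geranylgeraniol | OC/C=C(\C)CC/C=C(\C)CC/C=C(\C)CCC=C(C)C | starting material
12 | (2E,6E,10E)-1-bromo-3,7,11,15-tetramethylhexadeca-2,6,10,14-tetraene | BrC/C=C(\C)CC/C=C(\C)CC/C=C(\C)CCC=C(C)C | intermediate
13 | trimethyl[(5E,9E,13E)-6,10,14,18-tetramethylnonadeca-5,9,13,17-tetraen-1-yn-1-yl]silane | C[Si](C)(C)C#CCC/C=C(\C)CC/C=C(\C)CC/C=C(\C)CCC=C(C)C | intermediate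
14 | (2E,6E,10E,14E)-2,6,10,14-tetramethyl-19-(trimethylsilyl)nonadeca-2,6,10,14-tetraen-18-yn-1-ol | C[Si](C)(C)C#CCC/C=C(\C)CC/C=C(\C)CC/C=C(\C)CC/C=C(\C)CO | intermediate
15 | [(5E,9E,13E,17E)-19-bromo-6,10,14,18-tetramethylnonadeca-5,9,13,17-tetraen-1-yn-1-yl]trimethylsilane | C[Si](C)(C)C#CCC/C=C(\C)CC/C=C(\C)CC/C=C(\C)CC/C=C(\C)CBr | intermediate
16 | (R)-citronellyl bromide, (6R)-8-bromo-2,6-dimethyloct-2-ene | BrCC[C@H](C)CCC=C(C)C | starting material
17 | [(3R)-3,7-dimethyloct-6-en-1-yl]magnesium bromide | Br[Mg]CC[C@H](C)CCC=C(C)C | intermediate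
18 | trimethyl[(5E,9E,13E,17E,22S)-6,10,14,18,22,26-hexamethylheptacosa-5,9,13,17,25-pentaen-1-yn-1-yl]silane | C[Si](C)(C)C#CCC/C=C(\C)CC/C=C(\C)CC/C=C(\C)CC/C=C(\C)CCC[C@H](C)CCC=C(C)C | intermediate
19 | (5E,9E,13E,17E,22S)-6,10,14,18,22,26-hexamethylheptacosa-5,9,13,17,25-pentaen-1-yne | C#CCC/C=C(\C)CC/C=C(\C)CC/C=C(\C)CC/C=C(\C)CCC[C@H](C)CCC=C(C)C | intermediate
20 | dimethyl[(1E,5E,9E,13E,17E,22S)-2,6,10,14,18,22,26-heptamethylheptacosa-1,5,9,13,17,25-hexaen-1-yl]alumane | C[Al](C)/C=C(\C)CC/C=C(\C)CC/C=C(\C)CC/C=C(\C)CC/C=C(\C)CCC[C@H](C)CCC=C(C)C | intermediate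
21 | (3E,7E,11E,15E,19E,24S)-4,8,12,16,20,24,28-heptamethylnonacosa-1,3,7,11,15,19,27-heptaene | C=C/C=C(\C)CC/C=C(\C)CC/C=C(\C)CC/C=C(\C)CC/C=C(\C)CCC[C@H](C)CCC=C(C)C | intermediate
22 | 9-[(3E,7E,11E,15E,19E,24S)-4,8,12,16,20,24,28-heptamethylnonacosa-3,7,11,15,19,27-hexaen-1-yl]-9-borabicyclo[3.3.1]nonane | C1CCC2CCCC1B2CC/C=C(\C)CC/C=C(\C)CC/C=C(\C)CC/C=C(\C)CC/C=C(\C)CCC[C@H](C)CCC=C(C)C | intermediate
23 | 1-[(2E,6E,10Z,14E,18E,22E,26E,30E,35S)-11-chloro-3,7,15,19,23,27,31,35,39-nonamethyltetraconta-2,6,10,14,18,22,26,30,38-nonaen-1-yl]-2,3,4,5-tetramethoxy-6-methylbenzene | COc1c(OC)c(OC)c(OC)c(C)c1C/C=C(\C)CC/C=C(\C)CC/C=C(\Cl)CC/C=C(\C)CC/C=C(\C)CC/C=C(\C)CC/C=C(\C)CC/C=C(\C)CCC[C@H](C)CCC=C(C)C | intermediate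
24 | 1-[(2E,6E,10E,14E,18E,22E,26E,30E,35S)-3,7,11,15,19,23,27,31,35,39-decamethyltetraconta-2,6,10,14,18,22,26,30,38-nonaen-1-yl]-2,3,4,5-tetramethoxy-6-methylbenzene | COc1c(OC)c(OC)c(OC)c(C)c1C/C=C(\C)CC/C=C(\C)CC/C=C(\C)CC/C=C(\C)CC/C=C(\C)CC/C=C(\C)CC/C=C(\C)CC/C=C(\C)CCC[C@H](C)CCC=C(C)C | intermediate
25 | 2-[(2E,6E,10E,14E,18E,22E,26E,30E,35S)-3,7,11,15,19,23,27,31,35,39-decamethyltetraconta-2,6,10,14,18,22,26,30,38-nonaen-1-yl]-5,6-dimethoxy-3-methylcyclohexa-2,5-diene-1,4-dione | COC1=C(OC)C(=O)C(C/C=C(\C)CC/C=C(\C)CC/C=C(\C)CC/C=C(\C)CC/C=C(\C)CC/C=C(\C)CC/C=C(\C)CC/C=C(\C)CCC[C@H](C)CCC=C(C)C)=C(C)C1=O | target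

**Step count and risks**

Total step count: 14. Longest linear sequence: 9 steps (11 to 25 through steps 6 to 14); the ring-bearing fragment takes 5 steps (1 to 10) and joins in step 13.

Steps most likely to fail:

1. Step 13. The intermediate chloroalkene may react with a second alkylborane, oxidative addition into the hindered second C–Cl bond may be slow, or the alkene geometry may erode during the methylation. The fallback puts the methyl group in place before the fragments are joined and sets out from 10. Treatment with n-BuLi (THF, −78 °C) and then MeI should give the methylalkyne 1-[(2E,6E)-3,7-dimethyldodeca-2,6-dien-10-yn-1-yl]-2,3,4,5-tetramethoxy-6-methylbenzene F1. Hydrozirconation with an excess of Cp2Zr(H)Cl (THF, 50 °C, equilibration toward the less hindered alkenylzirconium) and iodination should give the vinyl iodide 1-[(2E,6E,10E)-11-iodo-3,7-dimethyldodeca-2,6,10-trien-1-yl]-2,3,4,5-tetramethoxy-6-methylbenzene F2. A two-component B-alkyl Suzuki–Miyaura coupling of F2 with alkylborane 22 (from 21 and 9-BBN; Pd(dppf)Cl2, AsPh3, Cs2CO3, DMF/THF/H2O, rt) should form the same C11–C12 bond with retention and comes back to the route at 24.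

2. Step 8. Oxidation may also occur at internal allylic positions, and the alcohol may be over-oxidised to the enal, so that material is lost at partial conversion. The fallback builds the (E)-allylic alcohol by olefination and sets out from 13. NBS in THF/H2O should give the terminal bromohydrin (6E,10E,14E)-3-bromo-2,6,10,14-tetramethyl-19-(trimethylsilyl)nonadeca-6,10,14-trien-18-yn-2-ol F3. NaH in THF should close it to the epoxide trimethyl[(5E,9E,13E)-16-(3,3-dimethyloxiran-2-yl)-6,10,14-trimethylhexadeca-5,9,13-trien-1-yn-1-yl]silane F4. H5IO6 should cleave this to the aldehyde (4E,8E,12E)-4,8,12-trimethyl-17-(trimethylsilyl)heptadeca-4,8,12-trien-16-ynal F5. An E-selective Wittig reaction with ethyl 2-(triphenylphosphoranylidene)propanoate (CH2Cl2, rt) should give the enoate ethyl (2E,6E,10E,14E)-2,6,10,14-tetramethyl-19-(trimethylsilyl)nonadeca-2,6,10,14-tetraen-18-ynoate F6. Reduction with DIBAL-H (CH2Cl2, −78 °C) comes back to the route at 14.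

3. Step 10. The Grignard reagent may attack with allylic transposition (SN2′) or undergo Wurtz-type homocoupling. The fallback uses a soft sulfone carbanion and sets out from 16. PhSO2Na in DMF at 60 °C should give the sulfone [(3R)-3,7-dimethyloct-6-en-1-yl]sulfonylbenzene F7. Deprotonation with n-BuLi (THF, −78 °C) and alkylation with 15 should give, by clean SN2 attack, the coupled sulfone trimethyl[(5E,9E,13E,17E,22R)-6,10,14,18,22,26-hexamethyl-20-(phenylsulfonyl)heptacosa-5,9,13,17,25-pentaen-1-yn-1-yl]silane F8 as a mixture of epimers at C20. Reductive desulfonylation with Na/Hg and Na2HPO4 in MeOH/THF at −20 °C should remove the sulfonyl group, and the methoxide formed should also cleave the alkynylsilane, so the fallback comes back to the route at 19.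

Further compounds
F1 | step 13 | 1-[(2E,6E)-3,7-dimethyldodeca-2,6-dien-10-yn-1-yl]-2,3,4,5-tetramethoxy-6-methylbenzene | COc1c(OC)c(OC)c(OC)c(C)c1C/C=C(\C)CC/C=C(\C)CCC#CC
F2 | step 13 | 1-[(2E,6E,10E)-11-iodo-3,7-dimethyldodeca-2,6,10-trien-1-yl]-2,3,4,5-tetramethoxy-6-methylbenzene | COc1c(OC)c(OC)c(OC)c(C)c1C/C=C(\C)CC/C=C(\C)CC/C=C(\C)I
F3 | step 8 | (6E,10E,14E)-3-bromo-2,6,10,14-tetramethyl-19-(trimethylsilyl)nonadeca-6,10,14-trien-18-yn-2-ol (racemic) | C[Si](C)(C)C#CCC/C=C(\C)CC/C=C(\C)CC/C=C(\C)CCC(Br)C(C)(C)O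
F4 | step 8 | trimethyl[(5E,9E,13E)-16-(3,3-dimethyloxiran-2-yl)-6,10,14-trimethylhexadeca-5,9,13-trien-1-yn-1-yl]silane (racemic) | C[Si](C)(C)C#CCC/C=C(\C)CC/C=C(\C)CC/C=C(\C)CCC1OC1(C)C
F5 | step 8 | (4E,8E,12E)-4,8,12-trimethyl-17-(trimethylsilyl)heptadeca-4,8,12-trien-16-ynal | C[Si](C)(C)C#CCC/C=C(\C)CC/C=C(\C)CC/C=C(\C)CCC=O
F6 | step 8 | ethyl (2E,6E,10E,14E)-2,6,10,14-tetramethyl-19-(trimethylsilyl)nonadeca-2,6,10,14-tetraen-18-ynoate | C[Si](C)(C)C#CCC/C=C(\C)CC/C=C(\C)CC/C=C(\C)CC/C=C(\C)C(=O)OCC
F7 | step 10 | [(3R)-3,7-dimethyloct-6-en-1-yl]sulfonylbenzene | O=S(=O)(CC[C@H](C)CCC=C(C)C)c1ccccc1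
F8 | step 10 | trimethyl[(5E,9E,13E,17E,22R)-6,10,14,18,22,26-hexamethyl-20-(phenylsulfonyl)heptacosa-5,9,13,17,25-pentaen-1-yn-1-yl]silane (epimers at C20) | C[Si](C)(C)C#CCC/C=C(\C)CC/C=C(\C)CC/C=C(\C)CC/C=C(\C)CC(C[C@H](C)CCC=C(C)C)S(=O)(=O)c1ccccc1
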